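**Retrosynthetic overview**

1. Feature: the cyclobutane C5–C6–C6'–C5' is spiro-fused at C5 and C5' to two 4-bromobutenolide rings (O1, C2=O, C3, C4–Br, C5), with O1/O1' trans, C6H(Br)/C6'H(Br) trans and each bromine anti to the neighbouring lactone oxygen. It is an (E)-bifuranylidenedione (C5=C5') plus a BrCH–CHBr unit; a C2 axis makes the two arms of this core homotopic, so the (S)/(R) pair at C7/C7' follows from an (S,S) compound by inverting either carbinol.
2. 16 ⇒ 14: Mitsunobu inversion with AcOH of the one free (S)-carbinol.
3. 14 ⇒ 12 + 13: crossed [2+2] photocycloaddition forming C5–C6 and C5'–C6' (the cyclobutane, the last ring formed).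
4. 12 ⇒ 7: oxidative C5–C5' homocoupling of a silyloxyfuran, dianion oxidation to C5=C5', desilylation, mono-acetylation.
5. 7 ⇒ 1 + 2: C3 butanoylation, C4 deoxybromination, CBS reduction (sets (S)-C7), silylation; both butenolide rings come ready-made from tetronic acid.

Key step: step 9

Remark: atoms are numbered as in the butenolide (O1, C2, C3, C4, C5; side-chain carbinol C7; cyclobutane CHBr carbons C6, C6'); the target SMILES is read as one (S)- and one (R)-1-acetoxybutyl arm on the C2-symmetric core.

**Route**

Step 1
Reactants: 1 tetronic acid; 2 butanoyl chloride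
Product: 4 3-butanoyl-4-hydroxyfuran-2(5H)-one (3-butanoyltetronic acid), via O-butanoyl tetronate 3 (not isolated)
Conditions: Et3N, CH2Cl2, 0 °C; then DMAP (0.3 equiv), rt; aq. HCl
Reagents that add atoms: none
Why: O-acylation of the vinylogous acid followed by DMAP-mediated O→C 1,3-acyl migration (Fries-type rearrangement used for 3-acyltetronic acids) should place the butanoyl group on C3, the chelated triketone enol being the thermodynamic sink.

Step 2
Reactants: 4 3-butanoyltetronic acid
Product: 5 4-bromo-3-butanoylfuran-2(5H)-one
Conditions: (COBr)2, DMF (cat.), CH2Cl2, 0 °C → rt; evaporation, used crude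
Reagents that add atoms: oxalyl bromide, O=C(Br)C(Br)=O
Why: Vilsmeier-type deoxybromination of a vinylogous acid, in which the ring enol oxygen at C4 is activated as an iminium ether and displaced by bromide through addition–elimination, as tetronic acids give 4-bromobutenolides and 2-acylcyclohexane-1,3-diones give 2-acyl-3-haloenones.

Step 3
Reactants: 5 4-bromo-3-butanoylfuran-2(5H)-one
Product: 6 (S)-4-bromo-3-(1-hydroxybutyl)furan-2(5H)-one
Conditions: (R)-Me-CBS oxazaborolidine (15 mol %), BH3·THF, THF, −40 °C; MeOH, then aq. NH4Cl
Reagents that add atoms: none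
Why: Corey–Bakshi–Shibata reduction, in which the flanked butenolide carbon C3 acts as the large and n-propyl as the small group, so the (R)-catalyst should deliver hydride to the face that gives (S)-C7 (the sense in which acetophenone gives (S)-1-phenylethanol), faster than borane touches the lactone or the electron-poor alkene.

Step 4
Reactants: 6 (S)-4-bromo-3-(1-hydroxybutyl)furan-2(5H)-one
Product: 7 (S)-4-bromo-2-(tert-butyldimethylsilyloxy)-3-[1-(tert-butyldimethylsilyloxy)butyl]furan
Conditions: TBSOTf (2.3 equiv), Et3N, CH2Cl2, 0 °C
Reagents that add atoms: tert-butyldimethylsilyl triflate (TBSOTf), CC(C)(C)[Si](C)(C)OS(=O)(=O)C(F)(F)F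
Why: Silyl triflate/amine soft enolisation silylates the alcohol and deprotonates C5 to the aromatic 2-silyloxyfuran, which turns C7–O into a poor leaving group for the electron-rich intermediates that follow and leaves C7 untouched.

Step 5
Reactants: 7 silyloxyfuran (two molecules)
Product: 8 C5–C5' linked bi{4-bromo-3-[(S)-1-(tert-butyldimethylsilyloxy)butyl]furan-2(5H)-one} (C5/C5' epimer mixture)
Conditions: Ag2O (1.1 equiv), DMSO/CH2Cl2, rt, dark
Reagents that add atoms: none
Why: Oxidative homocoupling of a silyl dienol ether with Ag2O (Ito–Saegusa type), in which one-electron oxidation gives a furan-2-oxyl radical that dimerises at C5 because C3 is fully substituted; the two new C5/C5' centres need no control since step 6 removes them.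

Step 6
Reactants: 8 bibutenolide bis-TBS ether
Product: 10 (E)-bifuranylidenedione (S,S)-bis-TBS ether (C5=C5' alkene), via dipotassium bifurandiolate 9 (not isolated)
Conditions: KN(SiMe3)2 (2.2 equiv), THF, −78 °C; then cannulated into I2 (1.05 equiv), THF, −78 → 0 °C
Reagents that add atoms: none
Why: Double γ-deprotonation gives the aromatic bifurandiolate 9, an extended hydroquinone dianion, which iodine oxidises by two electrons to the quinoid C5=C5' alkene (oxidation of a vicinal bis-enolate to an alkene); the anti conformer of 9 keeps the two C4 bromines apart and leads to the E isomer, which is also the thermodynamic one.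

Step 7
Reactants: 10 (E)-bifuranylidenedione bis-TBS ether
Product: 11 (E)-bifuranylidenedione (S,S)-diol
Conditions: aq. HF (48 %), MeCN, 0 °C → rt
Reagents that add atoms: none
Why: Acidic fluoride cleavage of the two secondary silyl ethers brings no base or nucleophile to the electrophilic trienedione and does not touch C7.

Step 8
Reactants: 11 (E)-bifuranylidenedione (S,S)-diol
Product: 12 (E)-bifuranylidenedione with one (S)-1-acetoxybutyl and one (S)-1-hydroxybutyl arm
Conditions: Ac2O (1.0 equiv), Sc(OTf)3 (1 mol %), MeCN, −20 °C; chromatography, recovered 11 recycled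
Reagents that add atoms: acetic anhydride, CC(=O)OC(C)=O
Why: Lewis-acid-catalysed acetylation with retention at C7; the two hydroxyls are exchanged by the C2 axis through the midpoint of C5=C5', so only one mono-acetate can form and the outcome is statistical, with diol and diacetate separable.

Step 9
Reactants: 12 (E)-bifuranylidenedione mono-acetate; 13 (E)-1,2-dibromoethene
Product: 14 dispiro tetrabromide with (S)-acetate and (S)-alcohol arms (O1/O1' trans, C6/C6' bromines trans and each anti to the vicinal lactone oxygen)
Conditions: hν (365 nm LED), 13 (30 equiv), degassed CH2Cl2, −40 °C; HPLC separation of isomers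
Reagents that add atoms: none
Why: Excitation of the trienedione at 365 nm (where neither 13 nor the product absorbs) and bromine-assisted intersystem crossing should give a triplet that relaxes by twisting about C5=C5' into two furan-2-oxyl radical halves; C5 adds to 13 to form C5–C6 and a triplet 1,4-biradical (furanoxyl at C5', α-bromoalkyl at C6'), which after spin inversion closes the four-membered ring by radical recombination at C5'–C6'. The closest known reactions are the [2+2] photocycloadditions of 1,2-dihaloethenes to excited enones and maleic anhydride and the head-to-head photodimerisation of γ-ylidenebutenolides at their exocyclic C=C. C5 and C5' should keep the trans O1/O1' arrangement of the E alkene because the cis alternative presses the two C4 vinyl bromides together on one face, and C6/C6' should close as the trans dibromide from the freely rotating biradical, whatever the geometry of 13. The step needs each C6–Br anti to the vicinal C5–O1 bond, which opposition of the C–Br and C–O dipoles favours and the C4 bromine opposes, and it needs addition to the Si,Si face of C5/C5'; in both low-strain rotamers of an (S)-C7 arm (C7–H eclipsing C3=C4, or C7–O in the ring plane toward C2=O) the propyl chain lies on the opposite face and leaves this face open. Both biases are weak, so a mixture of cyclobutane diastereomers is expected and 14 must be separated and assigned crystallographically; low temperature and a large excess of 13 are chosen to outrun loss of a bromine atom from the β-bromoalkyl radical end and self-dimerisation of 12.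

Step 10
Reactants: 14 dispiro tetrabromide, (S)-acetate/(S)-alcohol
Product: 16 target CNP0266230.1 ((S)-acetate/(R)-acetate), via oxyphosphonium acetate 15 (not isolated)
Conditions: PPh3, DIAD (betaine pre-formed, 0 °C), AcOH, THF, 0 °C → rt
Reagents that add atoms: acetic acid, CC(=O)O
Why: Mitsunobu reaction, in which the free (S)-carbinol is activated as oxyphosphonium salt 15 and displaced by acetate in an SN2 step with inversion to the (R)-acetate, ionisation being disfavoured by the electron-poor butenolide; because the two arms of the C2-symmetric core are homotopic this gives exactly the (S)/(R) pair of the target.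

**Compound list**

1 | tetronic acid (4-hydroxyfuran-2(5H)-one) | OC1=CC(=O)OC1 | starting material
2 | butanoyl chloride | CCCC(Cl)=O | starting material
3 | 5-oxo-2,5-dihydrofuran-3-yl butanoate (O-butanoyl tetronate) | CCCC(=O)OC1=CC(=O)OC1 | intermediate (not isolated)
4 | 3-butanoyl-4-hydroxyfuran-2(5H)-one | CCCC(=O)C1=C(O)COC1=O | intermediate
5 | 4-bromo-3-butanoylfuran-2(5H)-one | CCCC(=O)C1=C(Br)COC1=O | intermediate
6 | (S)-4-bromo-3-(1-hydroxybutyl)furan-2(5H)-one | CCC[C@H](O)C1=C(Br)COC1=O | intermediate
7 | (S)-4-bromo-2-(tert-butyldimethylsilyloxy)-3-[1-(tert-butyldimethylsilyloxy)butyl]furan | CCC[C@H](O[Si](C)(C)C(C)(C)C)c1c(Br)coc1O[Si](C)(C)C(C)(C)C | intermediate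
8 | C5–C5' linked bibutenolide, 4,4'-dibromo, 3,3'-bis[(S)-1-(TBSO)butyl], C5/C5' epimer mixture | CCC[C@H](O[Si](C)(C)C(C)(C)C)C1=C(Br)C(OC1=O)C1OC(=O)C([C@H](CCC)O[Si](C)(C)C(C)(C)C)=C1Br | intermediate
9 | dipotassium 3,3'-dibromo-4,4'-bis[(S)-1-(TBSO)butyl]-2,2'-bifuran-5,5'-diolate | CCC[C@H](O[Si](C)(C)C(C)(C)C)c1c(Br)c(oc1[O-])-c1oc([O-])c([C@H](CCC)O[Si](C)(C)C(C)(C)C)c1Br.[K+].[K+] | intermediate (not isolated)
10 | (E)-bifuranylidenedione (C5=C5', O1/O1' trans), Br at C4/C4', (S)-1-(TBSO)butyl at C3/C3' | CCC[C@H](O[Si](C)(C)C(C)(C)C)C1=C(Br)/C(OC1=O)=C2\OC(=O)C([C@H](CCC)O[Si](C)(C)C(C)(C)C)=C2Br | intermediate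
11 | (E)-bifuranylidenedione, Br at C4/C4', (S)-1-hydroxybutyl at C3/C3' | CCC[C@H](O)C1=C(Br)/C(OC1=O)=C2\OC(=O)C([C@H](CCC)O)=C2Br | intermediate
12 | (E)-bifuranylidenedione, Br at C4/C4', (S)-1-acetoxybutyl at C3, (S)-1-hydroxybutyl at C3' | CCC[C@H](OC(C)=O)C1=C(Br)/C(OC1=O)=C2\OC(=O)C([C@H](CCC)O)=C2Br | intermediate
13 | (E)-1,2-dibromoethene | Br/C=C/Br | starting material
14 | dispiro tetrabromide (cyclobutane C5–C6–C6'–C5'), (S)-acetate and (S)-alcohol arms | CCC[C@H](OC(C)=O)C1=C(Br)[C@@]2(OC1=O)[C@@H](Br)[C@H](Br)[C@@]21OC(=O)C([C@H](CCC)O)=C1Br | intermediate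
15 | oxyphosphonium acetate of 14 (C7'–O–PPh3+) | CCC[C@H](OC(C)=O)C1=C(Br)[C@@]2(OC1=O)[C@@H](Br)[C@H](Br)[C@@]21OC(=O)C([C@H](CCC)O[P+](c3ccccc3)(c3ccccc3)c3ccccc3)=C1Br.CC(=O)[O-] | intermediate (not isolated)
16 | CNP0266230.1, dispiro tetrabromide with (S)- and (R)-1-acetoxybutyl arms | CCC[C@H](OC(C)=O)C1=C(Br)[C@@]2(OC1=O)[C@@H](Br)[C@H](Br)[C@@]21OC(=O)C([C@@H](CCC)OC(C)=O)=C1Br | target

Total step count: 10. Longest linear sequence: 10 steps (1 → 16).

**Steps most likely to fail**

Step 9. The α-bromoalkyl radical end of the 1,4-biradical may expel a bromine atom before ring closure, and addition may take the wrong face or the wrong orientation of the CHBr groups, so that too little of the needed diastereomer forms. The fallback builds the same cyclobutane by the head-to-head photodimerisation known for γ-ylidenebutenolides (protoanemonin-to-anemonin type), which forms C6–C6' first and closes C5–C5' between two stabilised furanoxyl radicals. It sets out from 7. Aqueous formaldehyde with Yb(OTf)3 (cat.) in THF (aqueous Mukaiyama aldol at C5) should give the hydroxymethyl butenolide F1. MsCl/Et3N then eliminates it to the 5-methylene butenolide F2. Br2 in CH2Cl2 followed by Et3N (bromination–dehydrobromination of the exocyclic alkene) gives the (Z)-bromomethylene butenolide F3. Irradiation of F3 (350 nm, concentrated solution or thin film) should give, among its dimers, the bis-silyl dispiro tetrabromide F4, which after separation is desilylated with aq. HF in MeCN to the dispiro diol F5. Mono-acetylation of F5 under the conditions of step 8 comes back to the route at 14.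

Step 10. PPh3 may attack a bromine of the vicinal dibromide or the β-carbon of a bromobutenolide, or the activated hindered carbinol may eliminate instead of being displaced. The fallback inverts C7' by oxidation and reagent-controlled reduction. It sets out from 14. Dess–Martin periodinane in CH2Cl2 should give the ketone F6. (S)-Me-CBS oxazaborolidine with BH3·THF at −40 °C reduces it to the (R)-alcohol F7. Acetylation with Ac2O and Sc(OTf)3 (cat.) comes back to the route at 16.

Step 2. Activation may occur at the exocyclic enol tautomer, so that bromide enters at the side-chain carbonyl carbon instead of C4. The fallback fixes the regiochemistry by introducing bromine and the C3 carbon in one Vilsmeier–Haack–Arnold bromoformylation. It sets out from 1. PBr3/DMF in CHCl3 should give the bromo aldehyde F8. n-PrMgBr in THF at −78 °C (inverse addition) adds to the aldehyde to give the racemic carbinol F9. Dess–Martin oxidation comes back to the route at 5, where step 3 sets the configuration.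

**Further compounds**

F1 | step 9 | 4-bromo-5-(hydroxymethyl)-3-[(S)-1-(tert-butyldimethylsilyloxy)butyl]furan-2(5H)-one (C5 epimers) | CCC[C@H](O[Si](C)(C)C(C)(C)C)C1=C(Br)C(CO)OC1=O
F2 | step 9 | 4-bromo-5-methylene-3-[(S)-1-(tert-butyldimethylsilyloxy)butyl]furan-2(5H)-one | CCC[C@H](O[Si](C)(C)C(C)(C)C)C1=C(Br)C(=C)OC1=O
F3 | step 9 | (Z)-4-bromo-5-(bromomethylene)-3-[(S)-1-(tert-butyldimethylsilyloxy)butyl]furan-2(5H)-one | CCC[C@H](O[Si](C)(C)C(C)(C)C)C1=C(Br)/C(=C/Br)OC1=O
F4 | step 9 | dispiro tetrabromide with two (S)-1-(tert-butyldimethylsilyloxy)butyl arms | CCC[C@H](O[Si](C)(C)C(C)(C)C)C1=C(Br)[C@@]2(OC1=O)[C@@H](Br)[C@H](Br)[C@@]21OC(=O)C([C@H](CCC)O[Si](C)(C)C(C)(C)C)=C1Br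
F5 | step 9 | dispiro tetrabromide with two (S)-1-hydroxybutyl arms | CCC[C@H](O)C1=C(Br)[C@@]2(OC1=O)[C@@H](Br)[C@H](Br)[C@@]21OC(=O)C([C@H](CCC)O)=C1Br
F6 | step 10 | dispiro tetrabromide with (S)-1-acetoxybutyl and butanoyl arms | CCC[C@H](OC(C)=O)C1=C(Br)[C@@]2(OC1=O)[C@@H](Br)[C@H](Br)[C@@]21OC(=O)C(C(=O)CCC)=C1Br
F7 | step 10 | dispiro tetrabromide with (S)-1-acetoxybutyl and (R)-1-hydroxybutyl arms | CCC[C@H](OC(C)=O)C1=C(Br)[C@@]2(OC1=O)[C@@H](Br)[C@H](Br)[C@@]21OC(=O)C([C@@H](CCC)O)=C1Br
F8 | step 2 | 4-bromo-2-oxo-2,5-dihydrofuran-3-carbaldehyde | O=CC1=C(Br)COC1=O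
F9 | step 2 | racemic 4-bromo-3-(1-hydroxybutyl)furan-2(5H)-one | CCCC(O)C1=C(Br)COC1=O
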